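I counted lifetimes.

| setting | amber | violet | grey | summer | winter | noon | midnight |
|---|---|---|---|---|---|---|---|
| substrate | 0.020 M | 0.020 M | 0.020 M | 0.020 M | 0.020 M (fed, over 25 min) | 0.020 M | 0.020 M |
| coupling partner | 0.014 M | 0.014 M | 0.014 M | 0.0140 M (fed, over 25 min) | 0.0140 M | 0.0140 M (fed, over 25 min) | 0.0140 M |
| free catalyst | 1.5 mM | 1 mM | 2.2 mM | 1.5 mM | 1.5 mM | 1.5 mM | 1.5 mM |
| second catalyst | 100 µM | 100 µM | 100 µM | 100 µM | 100 µM | 100 µM | 100 µM |
| temperature | 20 °C | 31 °C | 20 °C | 25 °C | 25 °C |  | 25 °C |
| remark | run made earlier | run made earlier | run made earlier | all else is in the flask from the start; the feed brings no volume worth counting | all else is in the flask from the start; the feed brings no volume worth counting | the addition at 5 °C, then warmed to 25 °C; the feed brings no volume worth counting | everything together at the start |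
| time |  |  |  | 1.0 h | 1.0 h | 1.0 h | 1.0 h |

| run | time / min | target / % | substrate / % |
|---|---|---|---|
| amber | 15.0 | 21.2 | 72.5 |
| amber | 30.0 | 32.7 | 52.4 |
| amber | 50.0 | 43.8 | 33.4 |
| amber | 60.0 | 46.6 | 28.0 |
| violet | 15.0 | 20.9 | 60.8 |
| violet | 30.0 | 28.5 | 39.9 |
| violet | 50.0 | 34.3 | 19.7 |
| violet | 60.0 | 35.4 | 13.1 |
| grey | 5.00 | 11.2 | 85.8 |
| grey | 12.0 | 23.1 | 67.5 |
| grey | 25.0 | 37.7 | 44.7 |
| grey | 60.0 | 53.4 | 14.8 |

(readings scatter by 1 percentage point)

- the flask that comes out highest in amount of target, in percent of the substrate charged, or "all alike" when all lie within 1.5 percentage points (summer / winter / noon / midnight / all alike)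
- target at the end, in percent of the substrate charged, summer
- target at the end, in percent of the substrate charged, winter
- target at the end, in percent of the substrate charged, noon
- target at the end, in percent of the substrate charged, midnight



I took free catalyst as not used up, which makes substrate loss pseudo-first-order at a given catalyst charge. From the fall of substrate between the first and last readings, the amber run gave a rate of 0.0211 min⁻¹ at 1.5 mM and 20 °C. The violet run gave 0.0341 min⁻¹ at 1 mM and 31 °C. I scaled both to 1.5 mM and interpolated the logarithm in reciprocal temperature to 25 °C. This gave the lifetime τ of substrate: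

τ = 31.4 min

n = time / τ = 1.91

I carried n, the number of substrate lifetimes a flask holds.

Winter can be bracketed by two extreme versions. If its substrate all went in at the start, as in midnight, the part left would be exp(−n):

left = 14.8%

If it all went in at the end of the feed, the clock would run for 35.0 min:

left = 32.8%

Each portion fed to winter spends between those two times in the flask, so I placed real winter between the two figures. Averaging over the steady feed, I reckoned:

left = 22.6%

So winter keeps more substrate unturned than midnight. The count tells how much substrate has gone through, not how much of it became target.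

The forecast named midnight: summer 36%, winter 43%, noon 43.5%, midnight 47%. On winter it held: “Feeding substrate loses conversion.”

    substrate + free catalyst → free catalyst + intermediate (k = 21.0 L mol⁻¹ min⁻¹, Ea = 54.0 kJ mol⁻¹)
    coupling partner + second catalyst + intermediate → second catalyst + target (k = 14000 L² mol⁻² s⁻¹, Ea = 22.0 kJ mol⁻¹)
    intermediate → side product (k = 0.300 min⁻¹, Ea = 73.0 kJ mol⁻¹)
    substrate + second catalyst → spent catalyst (k = 2.00 L mol⁻¹ min⁻¹, Ea = 65.0 kJ mol⁻¹)
    (constants at 25 °C)

The flasks gave summer 38.0%, winter 44.2%, noon 43.8% and midnight 46.9%, so midnight came highest, as forecast. Midnight held 15% of its substrate at the end, against 14.8% from the count, and winter held 23%, against 22.6%. Neither flask had come to rest. At 10.0 h midnight has had 19.1 lifetimes and its substrate stands at 0%. Its target has risen by 4.3 percentage points to 51.2%, and its side product has gone from 36.6% to 48.5%. Winter's target at that time stands at 51.2%.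

(The readings come from a simulation on assumed constants, and the scatter is random.)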